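A target that falls steadily over a few readings invites a decay curve drawn towards zero, yet such readings leave open where the fall stops. In the ash run, at −25 °C, the first instants show target building: 4.1% of the substrate charged after 10.0 s, 10.7% after 40.0 s, and 16.7% after 60.0 s. The oak run, warmer at −20 °C, already reads 14.8% at 0.667 min, so its middle is a decline, through 11.7% at 3.00 min. Its end reads 9.8% at 5.00 min, which is 1.9 percentage points below the reading before it, against a scatter of 1 point on each reading, so the last stretch says little about where the fall stops.

The charges offer a handle before anything reacts, and it stands at 0.600 in the oak run: the charge ratio, first nucleophile charged per second nucleophile charged, against 0.900 in ash. If both nucleophiles compete for one reactive form of the substrate, the share heading for target is to be read from this ratio, which stands lower in oak than in ash. For the present amount in the oak flask, the reckoning here takes the last oak reading, with its scatter.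

all flasks: substrate 30 mM

| run | first nucleophile | second nucleophile | temperature | remark | time |
|---|---|---|---|---|---|
| oak | 36 mM | 60 mM | −20 °C | the very flask that is asked about, followed so far |  |
| ash | 54 mM | 60 mM | −25 °C | run made earlier |  |
| flask | 36.0 mM | 60.0 mM | −20 °C |  | 5.0 min |

oak run (percent of the substrate charged)

| time / min | target / % |
|---|---|
| 0.667 | 14.8 |
| 2.00 | 13.0 |
| 3.00 | 11.7 |
| 5.00 | 9.8 |

ash run (percent of the substrate charged)

| time / s | target / % |
|---|---|
| 10.0 | 4.1 |
| 20.0 | 7.2 |
| 40.0 | 10.7 |
| 60.0 | 16.7 |

(readings scatter by 1 percentage point)

- alpha: at 5.0 min add second nucleophile, 100% of the amount charged, then wait 5.0 min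
- gamma: change nothing and wait 5.0 min more
- epsilon: at 5.0 min raise the temperature by 25 K, then wait 5.0 min
- zeta: at 5.0 min take out 90% of the target then present, then wait 5.0 min

- removed target is counted in
- additions bring no volume worth counting

- target, in percent of the substrate first charged, at 5.0 min
- the remedy with the largest gain of target, or "none" below 2 percentage points (alpha / gamma / epsilon / zeta / none)
- target present, with what was taken out counted in, in percent of the substrate first charged, after gamma
- target present, with what was taken out counted in, in percent of the substrate first charged, after epsilon

The forecast gives 9.8% now, 6.1% after gamma and 1% after epsilon, and it names zeta as best, reading the oak run through “a fast reversible pre-equilibrium”.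

The flask gives 9.18%, 8.88% after gamma and 19.5% after epsilon. The best remedy is epsilon, with a gain of 10 points against 6.4 points for zeta.

    substrate → intermediate (k = 0.0148 /s, Ea = 65.0 kJ/mol)
    target ⇌ isomer of the product (K = 4.27, k = 0.0247 /s, Ea = 66.0 kJ/mol, ΔH = −26.0 kJ/mol)
    first nucleophile + intermediate → target (k = 136 /M/s, Ea = 40.0 kJ/mol)
    second nucleophile + intermediate → other capture product (k = 85.1 /M/s, Ea = 35.0 kJ/mol)
    (constants at −20 °C)

The path from target to isomer of the product, both ways, has the largest single effect on target in this flask: without it, target at 5.0 min stands at 46.3% instead of 9.18%. Part of epsilon's gain comes from isomer of the product returning to target: with that back reaction taken away, the gain of 10 points becomes −0.75 points. Target and isomer of the product relax with a half-life of 0.379 min, short against 5.0 min, so the charge ratio can be read through two constants. In this flask, 0.600 and the selectivity factor 1.60 give a capture share of 49.0%, and dividing by 5.27 gives 9.29%. In a neighbouring flask, with 36 mM of second nucleophile, the ratio is 1.00, the share 61.5%, the reckoning 11.7%, and that flask holds 11.5%.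

(The data were generated by integration with made-up constants.)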